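## The problem

Target 17 is a (2S)-flavan, that is a 3,4-dihydro-2H-chromene. Its benzo ring (ring A) is a phloroglucinol unit with free hydroxyls at C5 and C7, C2 carries a 4-hydroxyphenyl group (ring B), and C8, wedged between O1 and the C7 hydroxyl, carries a 2-(4-hydroxyphenyl)-1,2-dioxoethyl chain ending in ring D. C2 is the only stereocentre, so nothing in the molecule can relay its configuration; it must come from a catalyst or reagent and then be carried through untouched. It is also fragile. The C2–O1 bond is a benzylic ether para to the ring B oxygen and ionises under acid. Once the 4'-hydroxyl is free, base can open it through a para-quinone methide, helped by O1 being the oxygen of a 2-acylphenol; reclosure would racemise C2 and, through O5, could shift the chain from C8 to C6. The 1,2-diketone excludes a reductive finish (hydrogenolysis would reduce it) and a strongly basic one (benzilic acid rearrangement), so four phenols have to be uncovered under mild acid alone. Ring A has two almost equivalent nucleophilic carbons, C6 and C8, and the chain must go to C8 only. The handle for the key step is that C2 is bonded to O1, to ring B and to C3. With C3 as an alkene carbon this is a branched 1-arylallyl aryl ether, the product type of an enantioselective allylic etherification, and a vinyl group on C4a then allows C3=C4 to be closed by metathesis after the stereocentre exists.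

## Retrosynthesis

**17 from 16.** The last cut removes four methoxymethyl groups from the phenol oxygens. Acetal ethers are chosen over benzyl ethers (hydrogenolysis would endanger the diketone), over silyl or acyl groups (fluoride or base would generate the 4'-phenoxide that opens the pyran ring) and over methyl ethers (a strong Lewis acid would cleave C2–O1). Precursor 16 has the same skeleton but is robust toward bases, organometallics and oxidants. The forward step must cleave four acetals with dilute acid without ionising C2–O1.

**16 from 15.** The two carbonyl oxygens are removed and the dione carbons become the two carbons of a diarylalkyne. The neighbouring option, acylating an 8-metallated flavan with a preformed two-carbon dicarbonyl electrophile, was set aside: the ketone of such a reagent competes for the nucleophile, and the nucleophile would be a hindered, doubly ortho-oxygenated aryl anion. The alkyne is an inert mask that already holds both carbons in place. The oxidation must be neutral and must not π-activate the alkyne, because the C7 acetal oxygen and O1 sit next to it and could cyclise onto it.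

**15 from 13 and 14.** Cutting the C8–C(sp) bond splits the molecule into iodoflavan 13 and arylalkyne 14, so ring D arrives convergently in a Sonogashira coupling. The rod-shaped alkyne suits a position flanked by two oxygens better than an sp2 or sp3 partner would.

**13 from 12.** The C8–I bond is removed. Flavan 12 has no directing group other than its oxygens, so the forward iodination must choose C8 over C6. The tied-back ring oxygen beside C8, against two freely rotating acetal ethers beside C6, is what is relied on.

**12 from 11, and 11 from 10.** Saturating C3–C4 leads back to 2H-chromene 11, and cutting C3=C4 leads to diene 10, whose two terminal alkenes are joined by ring-closing metathesis. Both forward steps are neutral and leave C2 alone. The hydrogenation must spare the C2–O1 bond, which is allylic and benzylic in 11, and this calls for a homogeneous rhodium catalyst in place of palladium on carbon.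

**10 from 3 and 8 (key disconnection).** Cutting O1–C2 gives vinylphenol 3 and cinnamyl carbonate 8. Against closing the pyran first and setting C2 inside the ring, this cut creates the stereocentre intermolecularly under catalyst control, from two achiral fragments of similar size. Because 3 has a single free hydroxyl flanked by the vinyl group, O1 and C4 are fixed before any ring exists. The forward reaction needs branched regioselectivity, O- over C-allylation of a very electron-rich phenoxide, and high enantioselectivity, all under kinetic control.

**3 from 2 from 1.** The vinyl group of 3 comes from the formyl group of salicylaldehyde 2 by methylenation. 2 comes from 1 by protecting the two hydroxyls that are not needed, the third being held back by its hydrogen bond to the formyl group.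

**8 from 7, 6, 5 and 4; 14 from 5.** Carbonate 8 is the activated form of allylic alcohol 7, which comes from enoate 6 by reduction and 6 from aldehyde 5 by a two-carbon olefination. 5 is the protected form of 4. One-carbon homologation of the same aldehyde 5 gives alkyne 14, so rings B and D both derive from 4.

## Roads not taken

**Alternative 1:** An ortho-quinone methide oxa-Diels–Alder reaction cuts C3–C4 and O1–C2 together. The quinone methide released from hydroxymethyl ketone A2 would add to styrene A3 and give 8-acetylflavan A1 in one step.
- Merits: the pyran ring and two bonds form in one operation, the route to the flavan core is clearly shorter than the nine steps needed here to reach 12, and the C8 carbon substituent is present from the start, so the C6/C8 question never arises. On these points it is better than the chosen plan.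
- Weak points: the acetyl group still has to become an aryl diketone (α-arylation of a hindered ketone, then oxidation of the new methylene). Benzyl ethers would force a hydrogenolytic finish in the presence of the diketone. Most seriously, there is no established way to control the facial selectivity of such a cycloaddition with an unactivated styrene; known enantioselective variants depend on polar or chelating dienophiles.
- Comparison: since 17 is wanted as one enantiomer, the chosen plan's longer path is accepted in exchange for a stereocentre set by a catalyst of known behaviour.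

**Alternative 2:** This road cuts the bond between the two carbonyl carbons. A thiamine diphosphate-dependent benzaldehyde lyase would turn aldehyde 5 into an acyl anion equivalent and add it to flavan-8-carbaldehyde A5 to give benzoin A4, whose oxidation would give 16.
- Merits: the carbon–carbon bond forms in neutral aqueous medium one oxidation level below the diketone, ortho-substituted aldehydes do not serve as donors so the cross-coupling direction is clean, and no alkyne oxidation is needed. In mildness this endgame is better than Sonogashira coupling plus permanganate.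
- Weak points: A5 is large, lipophilic and doubly ortho-substituted, outside the acceptor range where the enzyme is established. The carbinol stereocentre it creates is thrown away. It solves neither C2 nor the C8 regiochemistry, so the flavan and its C8 functionalisation would still come from chemistry like steps 1 to 10.
- Comparison: it is an alternative endgame, not an alternative strategy; the chosen plan relies instead on couplings whose scope with hindered aryl iodides is known.

**Alternative 3:** This road cuts the C2–aryl bond. A chiral pyridine–oxazoline complex of divalent palladium would add boronic acid A7 to chromone A6 and give flavanone A8.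
- Merits: the stereocentre is set on a preformed bicycle in one catalytic step of an established reaction class, and the flavan skeleton is reached in far fewer steps than here. In step count it is better.
- Weak points: the 5- and 7-alkoxy groups make the chromone a poorer acceptor. C2 of A8 is β to a ketone and racemises by retro-oxa-Michael opening under base or heat. The C4 carbonyl must then be removed by reduction and ionic or hydrogenolytic deoxygenation, which generates a benzylic cation or uses palladium and hydrogen on a molecule carrying benzyl ethers and a labile C2–O1 bond. C8 functionalisation and a diketone-compatible deprotection would still be needed.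
- Comparison: the chosen plan never places a carbonyl at C4, so C2 cannot epimerise once set and no deoxygenation is required.

Key step: step 7

Assumption: 1, 4, all reagents and both enantiomers of the phosphoramidite ligand are purchased; the sense of induction of the ligand is taken from the usual behaviour of this catalyst family and would be confirmed on the first batch of 10.

## Route

Step 1
Reactants: 1 2,4,6-trihydroxybenzaldehyde
Product: 2 2-hydroxy-4,6-bis(methoxymethoxy)benzaldehyde
Conditions: MOMCl (2.1 equiv), i-Pr2NEt, CH2Cl2, 0 °C to rt
Reagents that add atoms: chloromethyl methyl ether, COCCl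
Why: O-alkylation of phenols; the para hydroxyl and one ortho hydroxyl react, while the remaining ortho hydroxyl is tied up in a hydrogen bond to the formyl oxygen and stays free when two equivalents are used.

Step 2
Reactants: 2 2-hydroxy-4,6-bis(methoxymethoxy)benzaldehyde
Product: 3 2-ethenyl-3,5-bis(methoxymethoxy)phenol
Conditions: Ph3PCH3Br (3 equiv), KOt-Bu (2.9 equiv), THF, 0 °C to rt; aq. NH4Cl
Reagents that add atoms: methyltriphenylphosphonium bromide, C[P+](c1ccccc1)(c1ccccc1)c1ccccc1.[Br-]
Why: Wittig methylenation; excess ylide first deprotonates the phenol and then olefinates the aldehyde, as is routine for salicylaldehydes. The acid-sensitive vinylphenol is worked up buffered and used at once.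

Step 3
Reactants: 4 4-hydroxybenzaldehyde
Product: 5 4-(methoxymethoxy)benzaldehyde
Conditions: MOMCl, i-Pr2NEt, CH2Cl2, 0 °C to rt
Reagents that add atoms: chloromethyl methyl ether, COCCl
Why: Straightforward O-alkylation of a phenol; the product serves both ring B and ring D.

Step 4
Reactants: 5 4-(methoxymethoxy)benzaldehyde
Product: 6 ethyl (2E)-3-[4-(methoxymethoxy)phenyl]prop-2-enoate
Conditions: (EtO)2P(O)CH2CO2Et, NaH, THF, 0 °C to rt
Reagents that add atoms: triethyl phosphonoacetate, CCOC(=O)CP(=O)(OCC)OCC
Why: Horner–Wadsworth–Emmons olefination with a stabilised phosphonate gives the E enoate.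

Step 5
Reactants: 6 ethyl (2E)-3-[4-(methoxymethoxy)phenyl]prop-2-enoate
Product: 7 (2E)-3-[4-(methoxymethoxy)phenyl]prop-2-en-1-ol
Conditions: i-Bu2AlH (2.2 equiv), CH2Cl2, −78 °C; aq. potassium sodium tartrate
Reagents that add atoms: none
Why: 1,2-Reduction of an enoate to the allylic alcohol with i-Bu2AlH at low temperature; alkene geometry and acetal are unaffected.

Step 6
Reactants: 7 (2E)-3-[4-(methoxymethoxy)phenyl]prop-2-en-1-ol
Product: 8 (2E)-3-[4-(methoxymethoxy)phenyl]prop-2-en-1-yl methyl carbonate
Conditions: ClCO2Me, pyridine, CH2Cl2, 0 °C
Reagents that add atoms: methyl chloroformate, COC(=O)Cl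
Why: Acylation of the primary alcohol with a chloroformate; the carbonate is the leaving group for step 7 and releases its own base on ionisation.

Step 7
Reactants: 3 2-ethenyl-3,5-bis(methoxymethoxy)phenol; 8 (2E)-3-[4-(methoxymethoxy)phenyl]prop-2-en-1-yl methyl carbonate
Product: 10 2-ethenyl-1,5-bis(methoxymethoxy)-3-({(1S)-1-[4-(methoxymethoxy)phenyl]prop-2-en-1-yl}oxy)benzene, via lithium 2-ethenyl-3,5-bis(methoxymethoxy)phenolate 9 (not isolated)
Conditions: 3, n-BuLi, THF, 0 °C; then 8, [Ir(cod)Cl]2 (2 mol %), (Sa,Sc,Sc)-binaphthyl-2,2'-diyl N,N-bis(1-phenylethyl)phosphoramidite (4 mol %, catalyst preactivated with n-PrNH2), THF, rt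
Reagents that add atoms: none
Why: This is the iridium-catalysed enantioselective allylic etherification of alkali aryloxides with cinnamyl carbonates, a known reaction that also tolerates ortho-substituted phenoxides. The cyclometalated monovalent iridium phosphoramidite complex ionises 8 with loss of carbon dioxide and methoxide to a trivalent allyliridium species, and aryloxide 9 attacks the aryl-bearing allyl terminus from the face opposite the metal, forming O1–C2. No ring closes. C2 is set by the catalyst alone, since the ligand decides which allyl face is bound to iridium; the (Sa,Sc,Sc) ligand is expected to give the (S)-ether, and its enantiomer is available should the sense prove opposite. Three selectivities are needed: branched over linear, which is the intrinsic preference of this catalyst; O- over C-allylation of the electron-rich ring, favoured by the lithium aryloxide in THF; and kinetic control, because the product can re-ionise. The last is helped by the poor leaving-group ability of the electron-rich aryloxide, by room temperature and acid-free conditions, and by stopping when 8 is consumed. Because 3 has one free hydroxyl next to its vinyl group, O1 and the future C4 are unambiguous.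

Step 8
Reactants: 10 2-ethenyl-1,5-bis(methoxymethoxy)-3-({(1S)-1-[4-(methoxymethoxy)phenyl]prop-2-en-1-yl}oxy)benzene
Product: 11 (2S)-5,7-bis(methoxymethoxy)-2-[4-(methoxymethoxy)phenyl]-2H-chromene
Conditions: second-generation Grubbs catalyst RuCl2(H2IMes)(PCy3)(=CHPh) (3 mol %), 1,4-benzoquinone (10 mol %), CH2Cl2, 40 °C
Reagents that add atoms: none
Why: Ring-closing metathesis forms C3=C4 and the six-membered pyran ring; the catalyst loads at the unhindered allyl ether alkene and closes onto the styrene. Benzoquinone suppresses ruthenium hydride isomerisation, which would move the double bond to C2 and erase the stereocentre.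

Step 9
Reactants: 11 (2S)-5,7-bis(methoxymethoxy)-2-[4-(methoxymethoxy)phenyl]-2H-chromene
Product: 12 (2S)-5,7-bis(methoxymethoxy)-2-[4-(methoxymethoxy)phenyl]-3,4-dihydro-2H-chromene
Conditions: H2 (1–3 bar), RhCl(PPh3)3 (5 mol %), toluene/EtOH, rt
Reagents that add atoms: none
Why: Homogeneous hydrogenation with Wilkinson's catalyst saturates the cis-disubstituted C3=C4 bond without hydrogenolysis of the allylic, benzylic C2–O1 bond that palladium on carbon would threaten; C2 is not involved.

Step 10
Reactants: 12 (2S)-5,7-bis(methoxymethoxy)-2-[4-(methoxymethoxy)phenyl]-3,4-dihydro-2H-chromene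
Product: 13 (2S)-8-iodo-5,7-bis(methoxymethoxy)-2-[4-(methoxymethoxy)phenyl]-3,4-dihydro-2H-chromene
Conditions: NIS (1.0 equiv), DMF, 0 °C, dark
Reagents that add atoms: N-iodosuccinimide, O=C1CCC(=O)N1I
Why: Electrophilic aromatic iodination of ring A, which is far more nucleophilic than ring B. C8 should be preferred over C6 because it is flanked by the tied-back ring oxygen instead of two freely rotating acetal ethers, as known for halogenation of 5,7-di-O-alkylated flavans; neutral conditions spare the acetals.

Step 11
Reactants: 5 4-(methoxymethoxy)benzaldehyde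
Product: 14 1-ethynyl-4-(methoxymethoxy)benzene
Conditions: dimethyl (1-diazo-2-oxopropyl)phosphonate, K2CO3, MeOH, rt
Reagents that add atoms: dimethyl (1-diazo-2-oxopropyl)phosphonate, CC(=O)C(=[N+]=[N-])P(=O)(OC)OC
Why: Seyferth–Gilbert homologation in its Ohira–Bestmann form; methanolysis of the reagent gives the diazomethylphosphonate anion, which adds to the aldehyde and loses phosphate and nitrogen to give the terminal alkyne under base too mild to touch the acetal.

Step 12
Reactants: 13 (2S)-8-iodo-5,7-bis(methoxymethoxy)-2-[4-(methoxymethoxy)phenyl]-3,4-dihydro-2H-chromene; 14 1-ethynyl-4-(methoxymethoxy)benzene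
Product: 15 (2S)-5,7-bis(methoxymethoxy)-2-[4-(methoxymethoxy)phenyl]-8-{[4-(methoxymethoxy)phenyl]ethynyl}-3,4-dihydro-2H-chromene
Conditions: PdCl2(PPh3)2 (5 mol %), CuI (5 mol %), Et3N/DMF, 60 °C, degassed
Reagents that add atoms: none
Why: Sonogashira coupling; aryl iodides flanked by two alkoxy groups are known to couple, and the linear alkyne meets little steric resistance at C8. Excess 14 and exclusion of air counter oxidative homocoupling.

Step 13
Reactants: 15 (2S)-5,7-bis(methoxymethoxy)-2-[4-(methoxymethoxy)phenyl]-8-{[4-(methoxymethoxy)phenyl]ethynyl}-3,4-dihydro-2H-chromene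
Product: 16 1-[(2S)-5,7-bis(methoxymethoxy)-2-[4-(methoxymethoxy)phenyl]-3,4-dihydro-2H-chromen-8-yl]-2-[4-(methoxymethoxy)phenyl]ethane-1,2-dione
Conditions: KMnO4, NaHCO3, MgSO4, acetone/H2O, 0 °C to rt
Reagents that add atoms: potassium permanganate, [K+].[O-][Mn](=O)(=O)=O
Why: Buffered permanganate oxidation of a diarylalkyne to the benzil through a cyclic manganate ester. The neutral medium contains no π-acid, so the C7 acetal oxygen and O1 are not induced to attack the alkyne, and the acetals and C2 stay intact.

Step 14
Reactants: 16 1-[(2S)-5,7-bis(methoxymethoxy)-2-[4-(methoxymethoxy)phenyl]-3,4-dihydro-2H-chromen-8-yl]-2-[4-(methoxymethoxy)phenyl]ethane-1,2-dione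
Product: 17 1-[(2S)-5,7-dihydroxy-2-(4-hydroxyphenyl)-3,4-dihydro-2H-chromen-8-yl]-2-(4-hydroxyphenyl)ethane-1,2-dione
Conditions: HCl (2 M) in MeOH/THF, rt
Reagents that add atoms: none
Why: Acid-catalysed acetal exchange with methanol frees the four phenols. Dilute acid at room temperature is the medium the flavan ether tolerates best, and neither base nor reductant meets the diketone or C2.

## Compound list

1 | 2,4,6-trihydroxybenzaldehyde | O=Cc1c(O)cc(O)cc1O | starting material
2 | 2-hydroxy-4,6-bis(methoxymethoxy)benzaldehyde | COCOc1cc(O)c(C=O)c(OCOC)c1 | intermediate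
3 | 2-ethenyl-3,5-bis(methoxymethoxy)phenol | C=Cc1c(O)cc(OCOC)cc1OCOC | intermediate
4 | 4-hydroxybenzaldehyde | O=Cc1ccc(O)cc1 | starting material
5 | 4-(methoxymethoxy)benzaldehyde | COCOc1ccc(C=O)cc1 | intermediate
6 | ethyl (2E)-3-[4-(methoxymethoxy)phenyl]prop-2-enoate | CCOC(=O)/C=C/c1ccc(OCOC)cc1 | intermediate
7 | (2E)-3-[4-(methoxymethoxy)phenyl]prop-2-en-1-ol | OC/C=C/c1ccc(OCOC)cc1 | intermediate
8 | (2E)-3-[4-(methoxymethoxy)phenyl]prop-2-en-1-yl methyl carbonate | COC(=O)OC/C=C/c1ccc(OCOC)cc1 | intermediate
9 | lithium 2-ethenyl-3,5-bis(methoxymethoxy)phenolate | [Li+].[O-]c1cc(OCOC)cc(OCOC)c1C=C | intermediate (not isolated)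
10 | 2-ethenyl-1,5-bis(methoxymethoxy)-3-({(1S)-1-[4-(methoxymethoxy)phenyl]prop-2-en-1-yl}oxy)benzene | C=C[C@H](Oc1cc(OCOC)cc(OCOC)c1C=C)c1ccc(OCOC)cc1 | intermediate
11 | (2S)-5,7-bis(methoxymethoxy)-2-[4-(methoxymethoxy)phenyl]-2H-chromene | COCOc1cc(OCOC)c2c(c1)O[C@H](c1ccc(OCOC)cc1)C=C2 | intermediate
12 | (2S)-5,7-bis(methoxymethoxy)-2-[4-(methoxymethoxy)phenyl]-3,4-dihydro-2H-chromene | COCOc1cc(OCOC)c2c(c1)O[C@H](c1ccc(OCOC)cc1)CC2 | intermediate
13 | (2S)-8-iodo-5,7-bis(methoxymethoxy)-2-[4-(methoxymethoxy)phenyl]-3,4-dihydro-2H-chromene | COCOc1cc(OCOC)c2c(c1I)O[C@H](c1ccc(OCOC)cc1)CC2 | intermediate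
14 | 1-ethynyl-4-(methoxymethoxy)benzene | C#Cc1ccc(OCOC)cc1 | intermediate
15 | (2S)-5,7-bis(methoxymethoxy)-2-[4-(methoxymethoxy)phenyl]-8-{[4-(methoxymethoxy)phenyl]ethynyl}-3,4-dihydro-2H-chromene | COCOc1cc(OCOC)c2c(c1C#Cc1ccc(OCOC)cc1)O[C@H](c1ccc(OCOC)cc1)CC2 | intermediate
16 | 1-[(2S)-5,7-bis(methoxymethoxy)-2-[4-(methoxymethoxy)phenyl]-3,4-dihydro-2H-chromen-8-yl]-2-[4-(methoxymethoxy)phenyl]ethane-1,2-dione | COCOc1cc(OCOC)c2c(c1C(=O)C(=O)c1ccc(OCOC)cc1)O[C@H](c1ccc(OCOC)cc1)CC2 | intermediate
17 | 1-[(2S)-5,7-dihydroxy-2-(4-hydroxyphenyl)-3,4-dihydro-2H-chromen-8-yl]-2-(4-hydroxyphenyl)ethane-1,2-dione | O=C(C(=O)c1c(O)cc(O)c2c1O[C@H](c1ccc(O)cc1)CC2)c1ccc(O)cc1 | target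

## Step count and least certain steps

Total: 14 steps. Longest linear sequence: 11 steps (from 4 through steps 3, 4, 5, 6, 7, 8, 9, 10, 12, 13 and 14).

**Step 7 (key step).**
- Most likely to go wrong: allylation at a ring carbon of the very electron-rich phenoxide instead of at oxygen; re-ionisation of the product ether by the catalyst, which erodes enantiopurity and drifts toward the linear cinnamyl ether; and lowered facial selectivity from the ortho vinyl group and the electron-rich allyl partner.
- Fallback: O1–C2 is closed instead by an intramolecular Mitsunobu displacement on a reagent-controlled carbinol. Setting out from 2, aldol condensation (KOH, EtOH) with 1-[4-(methoxymethoxy)phenyl]ethan-1-one F1, made from 4-hydroxyacetophenone and MOMCl, gives the 2-hydroxychalcone F2. Hydrogenation of its enone double bond (H2, RhCl(PPh3)3) gives the dihydrochalcone F3. Asymmetric transfer hydrogenation with RuCl[(R,R)-TsDPEN](p-cymene) and HCO2H/Et3N, using the catalyst enantiomer that delivers the (R)-carbinol, gives the (R)-hydroxypropylphenol F4. PPh3 and diisopropyl azodicarboxylate then close the ring with inversion, and the detour rejoins the route at 12.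

**Step 10.**
- Most likely to go wrong: competing iodination at C6 or double iodination, because C6 and C8 are electronically alike and only sterics separate them.
- Fallback: the iodine is placed before the rings are assembled, where the chelated hydroxyl of 2 directs it to its free ortho position, as known for the corresponding acetophenones. Setting out from 2, iodination (benzyltrimethylammonium dichloroiodate, NaHCO3, CH2Cl2/MeOH) gives the iodoaldehyde F5 and Wittig methylenation gives the iodovinylphenol F6. Etherification with 8 under the conditions of step 7 gives the iodo diene F7, now from a phenoxide flanked on both sides. Metathesis gives the 8-iodo-2H-chromene F8, and rhodium hydrogenation as in step 9 rejoins the route at 13.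

**Step 12.**
- Most likely to go wrong: slow oxidative addition of zerovalent palladium into the electron-rich C8–I bond between two oxygens, leaving room for homocoupling of 14 and reductive loss of iodine.
- Fallback: the roles are exchanged so that the hindered ring carries the alkyne. Setting out from 13, iodine–lithium exchange (n-BuLi, THF, −78 °C) and quenching with DMF give the flavan-8-carbaldehyde F9. Ohira–Bestmann homologation as in step 11 gives the 8-ethynylflavan F10. Sonogashira coupling with unhindered 1-iodo-4-(methoxymethoxy)benzene F11, made from 4-iodophenol and MOMCl, rejoins the route at 15.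

**Step 13.**
- Most likely to go wrong: over-oxidation, either cleavage of the dione to two acids or attack of permanganate on ring A or the benzylic C2–H; or stalling because the lipophilic alkyne dissolves poorly in aqueous acetone.
- Fallback: the oxygens are introduced stepwise. Setting out from 15, semi-hydrogenation (H2, Pd/CaCO3 poisoned with Pb(OAc)2, quinoline) gives the (Z)-stilbene F12. Catalytic OsO4 with N-methylmorpholine N-oxide gives the syn-diol F13 as a pair of diastereomers. Swern oxidation of both carbinols (DMSO, (COCl)2, Et3N, −78 °C) rejoins the route at 16.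

**Step 14.**
- Most likely to go wrong: acid-promoted ionisation of C2–O1 competing with acetal cleavage, leading to loss of enantiopurity or reclosure through O5 with migration of the chain to C6.
- Fallback: the acid step is moved to a stage where O1 is not yet the oxygen of a 2-acylphenol, and the finish becomes neutral. Setting out from 15, HCl in MeOH gives the tetraphenol alkyne F14 and Ac2O/pyridine gives the tetraacetate alkyne F15. Permanganate oxidation as in step 13 gives the tetraacetate diketone F16. Deacetylation with Candida antarctica lipase B and n-butanol in tert-butyl methyl ether, without acid or base, then gives 17.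

## Further compounds

F1 | step 7 | 1-[4-(methoxymethoxy)phenyl]ethan-1-one | CC(=O)c1ccc(OCOC)cc1
F2 | step 7 | (2E)-3-[2-hydroxy-4,6-bis(methoxymethoxy)phenyl]-1-[4-(methoxymethoxy)phenyl]prop-2-en-1-one | O=C(/C=C/c1c(O)cc(OCOC)cc1OCOC)c1ccc(OCOC)cc1
F3 | step 7 | 3-[2-hydroxy-4,6-bis(methoxymethoxy)phenyl]-1-[4-(methoxymethoxy)phenyl]propan-1-one | O=C(CCc1c(O)cc(OCOC)cc1OCOC)c1ccc(OCOC)cc1
F4 | step 7 | 2-{(3R)-3-hydroxy-3-[4-(methoxymethoxy)phenyl]propyl}-3,5-bis(methoxymethoxy)phenol | O[C@H](CCc1c(O)cc(OCOC)cc1OCOC)c1ccc(OCOC)cc1
F5 | step 10 | 2-hydroxy-3-iodo-4,6-bis(methoxymethoxy)benzaldehyde | COCOc1cc(OCOC)c(C=O)c(O)c1I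
F6 | step 10 | 2-ethenyl-6-iodo-3,5-bis(methoxymethoxy)phenol | C=Cc1c(O)c(I)c(OCOC)cc1OCOC
F7 | step 10 | 2-ethenyl-4-iodo-1,5-bis(methoxymethoxy)-3-({(1S)-1-[4-(methoxymethoxy)phenyl]prop-2-en-1-yl}oxy)benzene | C=C[C@H](Oc1c(I)c(OCOC)cc(OCOC)c1C=C)c1ccc(OCOC)cc1
F8 | step 10 | (2S)-8-iodo-5,7-bis(methoxymethoxy)-2-[4-(methoxymethoxy)phenyl]-2H-chromene | COCOc1cc(OCOC)c2c(c1I)O[C@H](c1ccc(OCOC)cc1)C=C2
F9 | step 12 | (2S)-5,7-bis(methoxymethoxy)-2-[4-(methoxymethoxy)phenyl]-3,4-dihydro-2H-chromene-8-carbaldehyde | COCOc1cc(OCOC)c2c(c1C=O)O[C@H](c1ccc(OCOC)cc1)CC2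
F10 | step 12 | (2S)-8-ethynyl-5,7-bis(methoxymethoxy)-2-[4-(methoxymethoxy)phenyl]-3,4-dihydro-2H-chromene | COCOc1cc(OCOC)c2c(c1C#C)O[C@H](c1ccc(OCOC)cc1)CC2
F11 | step 12 | 1-iodo-4-(methoxymethoxy)benzene | COCOc1ccc(I)cc1
F12 | step 13 | (2S)-5,7-bis(methoxymethoxy)-2-[4-(methoxymethoxy)phenyl]-8-{(Z)-2-[4-(methoxymethoxy)phenyl]ethenyl}-3,4-dihydro-2H-chromene | COCOc1cc(OCOC)c2c(c1/C=C\c1ccc(OCOC)cc1)O[C@H](c1ccc(OCOC)cc1)CC2
F13 | step 13 | 1-[(2S)-5,7-bis(methoxymethoxy)-2-[4-(methoxymethoxy)phenyl]-3,4-dihydro-2H-chromen-8-yl]-2-[4-(methoxymethoxy)phenyl]ethane-1,2-diol (syn-diol, both diastereomers, carbinol centres not specified) | COCOc1cc(OCOC)c2c(c1C(O)C(O)c1ccc(OCOC)cc1)O[C@H](c1ccc(OCOC)cc1)CC2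
F14 | step 14 | (2S)-2-(4-hydroxyphenyl)-8-[(4-hydroxyphenyl)ethynyl]-3,4-dihydro-2H-chromene-5,7-diol | Oc1ccc(cc1)C#Cc1c(O)cc(O)c2c1O[C@H](c1ccc(O)cc1)CC2
F15 | step 14 | (2S)-2-[4-(acetyloxy)phenyl]-8-{[4-(acetyloxy)phenyl]ethynyl}-3,4-dihydro-2H-chromene-5,7-diyl diacetate | CC(=O)Oc1ccc(cc1)C#Cc1c(OC(C)=O)cc(OC(C)=O)c2c1O[C@H](c1ccc(OC(C)=O)cc1)CC2
F16 | step 14 | (2S)-2-[4-(acetyloxy)phenyl]-8-{[4-(acetyloxy)phenyl](oxo)acetyl}-3,4-dihydro-2H-chromene-5,7-diyl diacetate | CC(=O)Oc1ccc(cc1)C(=O)C(=O)c1c(OC(C)=O)cc(OC(C)=O)c2c1O[C@H](c1ccc(OC(C)=O)cc1)CC2
A1 | alternative 1 | 1-[(2S)-5,7-bis(benzyloxy)-2-[4-(benzyloxy)phenyl]-3,4-dihydro-2H-chromen-8-yl]ethan-1-one | CC(=O)c1c(OCc3ccccc3)cc(OCc3ccccc3)c2c1O[C@H](c1ccc(OCc3ccccc3)cc1)CC2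
A2 | alternative 1 | 1-[4,6-bis(benzyloxy)-2-hydroxy-3-(hydroxymethyl)phenyl]ethan-1-one | CC(=O)c1c(O)c(CO)c(OCc2ccccc2)cc1OCc1ccccc1
A3 | alternative 1 | 1-(benzyloxy)-4-ethenylbenzene | C=Cc1ccc(OCc2ccccc2)cc1
A4 | alternative 2 | (2R)-2-[(2S)-5,7-bis(methoxymethoxy)-2-[4-(methoxymethoxy)phenyl]-3,4-dihydro-2H-chromen-8-yl]-2-hydroxy-1-[4-(methoxymethoxy)phenyl]ethan-1-one | O=C(c1ccc(OCOC)cc1)[C@H](O)c1c(OCOC)cc(OCOC)c2c1O[C@H](c1ccc(OCOC)cc1)CC2
A5 | alternative 2 | (2S)-5,7-bis(methoxymethoxy)-2-[4-(methoxymethoxy)phenyl]-3,4-dihydro-2H-chromene-8-carbaldehyde | COCOc1cc(OCOC)c2c(c1C=O)O[C@H](c1ccc(OCOC)cc1)CC2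
A6 | alternative 3 | 5,7-bis(benzyloxy)-4H-chromen-4-one | O=c1ccoc2cc(OCc3ccccc3)cc(OCc3ccccc3)c12
A7 | alternative 3 | [4-(benzyloxy)phenyl]boronic acid | OB(O)c1ccc(OCc2ccccc2)cc1
A8 | alternative 3 | (2S)-5,7-bis(benzyloxy)-2-[4-(benzyloxy)phenyl]-2,3-dihydro-4H-chromen-4-one | O=C1C[C@@H](c2ccc(OCc3ccccc3)cc2)Oc2cc(OCc3ccccc3)cc(OCc3ccccc3)c21
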